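The runs were generated by integration with constants of no real substance; scatter was added.

The share at 20 min in this flask cannot be read from the readings so far, because the first of them comes later, at 0.500 d, so you reach it from the other end.

| setting | epsilon | flask |
|---|---|---|
| substrate | 2.7 M | 2.7 M |
| other conformer | 0.675 M | 0.675 M |
| remark | the very flask that is asked about, followed so far |  |
| time |  | 15 d |

epsilon run (percent of the substrate and other conformer together charged)

| time / d | isomer of the product A / % | target / % |
|---|---|---|
| 0.500 | 27.9 | 21.6 |
| 1.04 | 37.6 | 25.0 |
| 1.67 | 40.7 | 26.2 |
| 2.08 | 41.2 | 25.2 |
| 2.50 | 41.8 | 25.8 |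
| 3.00 | 42.0 | 25.6 |

(scatter of a reading: 0.3 percentage points)

- share of isomer of the product A in isomer of the product A plus target at 20 min
- share of isomer of the product A in isomer of the product A plus target at 15 d
- which of isomer of the product A and target there is more of at 15 d

- percentages count the substrate that a species holds: one side product counts as two
- steps under discussion: substrate <-> other conformer; substrate -> target; other conformer -> isomer of the product A; target <-> isomer of the product B; substrate + target -> side product; substrate <-> dormant form

From 2.08 d on, the readings of this flask hold the share of isomer of the product A in it plus target (a selectivity) near 62.1 %. I take that reading as the end share, with isomer of the product A in the lead. The share stands 5.8 percentage points below it at 0.500 d and 2.1 points below it at 1.04 d. If that gap shrinks by a constant factor per day, its rate is 1.90 d⁻¹. Run back to 20 min, the gap is 15 points, so my early share is 47.6 %. I carry this climb, the points the share rises from 20 min to the end.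

The forecast, lower than mine at the early time, gave a share of 43 % (32 % to 53 %) at 20 min and 62.5 % (61 % to 67 %) at 15 d, with isomer of the product A ahead: “A stays ahead.”

The flask gives a share of 49.7 % at 20 min and 62.0 % at 15 d, with isomer of the product A at 43.1 % against target at 26.4 % at 15 d.

    substrate ⇌ other conformer, settled at all times (K = 0.110)
    substrate → target (k = 7.10 × 10⁻⁴ min⁻¹)
    other conformer → isomer of the product A (k = 0.00630 min⁻¹)
    target ⇌ isomer of the product B (K = 0.480, k = 7.00 × 10⁻⁴ min⁻¹)
    substrate + target → side product (k = 1.50 × 10⁻⁴ M⁻¹ min⁻¹)
    substrate ⇌ dormant form (K = 9.20, k = 1.80 × 10⁻⁴ min⁻¹)

In this flask, isomer of the product A and target stand level at 0.0298 d, at 2.60 % each. The climb in this flask comes to 12 points, against my 15 points.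

In the neighbour flask with 1.1 M of substrate, the carried climb, taken over unchanged as an estimate, gives a rise of 15 points from 20 min to the end. The computed share there goes from 49.6 % to 60.7 %, a climb of 11 points.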